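**Plan**

- Target numbering: C1 is the carboxyl carbon; ring A is C3(Et)=C4–C5(Me)–C6–C11; ring B is C6–C7(Me)=C8–C9(Et, dienyl C12–C15)–C10(Me, C1)–C11. Ring B is a cyclohex-3-ene-1-carboxylic acid whose quaternary pair C9–C10 lies allylic to C7=C8. The first cut is therefore C9–C10, with C7=C8 returned to a C7–O bond: a trans-fused δ-lactone (C7–O–C1) set up for an enolate Claisen ring contraction.
- Further cuts: C14=C15, C12=C13 and C8=C9 (three olefinations back to a C8 aldehyde); C7–O (carboxylate opening of a C7–C8 epoxide); C10–C11 (Ireland–Claisen of a ring A propanoate); C3–ethyl (Negishi); C5–methyl and C6–C7 (conjugate addition and alkylation on the silyloxycyclopentenone).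
- Forward order: ring A is bought as the cyclopentenone; the lactone ring closes in step 11; the triene is grown on the lactone; ring B closes last, in step 17, as the lactone ring is lost.
- Stereochemistry: C6 and C5 come from the (S)-silyloxy group. The C4 carbinol (reagent-controlled reduction) is relayed to C11. C7 comes from Sharpless epoxidation followed by inversion. C9 and C10 come from C7 and the (E)-C8=C9 geometry through the boat of step 17.

Key step: step 17

Remarks: Atom numbers in the text are those of the target. The C10 configuration set in step 11 is of no consequence, because C10 becomes trigonal in step 17. Compounds 20 to 23 and 27 to 29 are written as the epimer with the equatorial C10 methyl group; either epimer or a mixture is carried on.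

**Route**

Step 1
Reactants: 1 but-2-yn-1-ol
Product: 2 tert-butyl(but-2-yn-1-yloxy)dimethylsilane
Conditions: t-BuMe2SiCl, imidazole, CH2Cl2, 0 → 23 °C
Reagents that add atoms: tert-butyldimethylsilyl chloride, CC(C)(C)[Si](C)(C)Cl
Why: Standard silyl ether formation masks the primary hydroxyl for the organometallic chemistry of steps 2 and 3.

Step 2
Reactants: 2 tert-butyl(but-2-yn-1-yloxy)dimethylsilane
Product: 4 tert-butyl{[(2E)-3-iodobut-2-en-1-yl]oxy}dimethylsilane, via alkenylzirconocene 3 (not isolated)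
Conditions: Cp2Zr(H)Cl (1.5 equiv), THF, 50 °C; then I2, 0 °C
Reagents that add atoms: iodine, II
Why: Hydrozirconation adds Zr–H syn and, once equilibrated by the excess hydride, should carry zirconium on the alkyne carbon next to the small methyl group, so that iodinolysis with retention gives the (E)-3-iodoalkene that fixes the C7=C8 geometry needed in step 10.

Step 3
Reactants: 4 tert-butyl{[(2E)-3-iodobut-2-en-1-yl]oxy}dimethylsilane; 5 (S)-4-(tert-butyldimethylsilyloxy)cyclopent-2-en-1-one
Product: 9 (2S,3R,4S)-4-(tert-butyldimethylsilyloxy)-3-[(2E)-4-(tert-butyldimethylsilyloxy)but-2-en-2-yl]-2-methylcyclopentan-1-one, via alkenyllithium 6 (not isolated), via alkenylzincate 7 (not isolated), via zinc enolate 8 (not isolated)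
Conditions: 4, t-BuLi (2 equiv), Et2O, −78 °C; Me2Zn, −78 → 0 °C; 5, THF, −78 °C; then HMPA, MeI, −78 → −40 °C
Reagents that add atoms: iodomethane, CI
Why: In this three-component coupling (conjugate addition, then enolate alkylation) the alkenyl group of the mixed zincate should add to the face of 5 opposite the silyloxy group (sets C6) and the zinc enolate should be methylated trans to the new neighbour (sets C5), the trans arrangement of lithium and CH2OSi in 6 excluding silyl migration.

Step 4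
Reactants: 9 (2S,3R,4S)-4-(tert-butyldimethylsilyloxy)-3-[(2E)-4-(tert-butyldimethylsilyloxy)but-2-en-2-yl]-2-methylcyclopentan-1-one
Product: 10 (4R,5S)-4-[(2E)-4-(tert-butyldimethylsilyloxy)but-2-en-2-yl]-5-methylcyclopent-2-en-1-one
Conditions: DBU, CH2Cl2, 0 °C, short contact
Reagents that add atoms: none
Why: E1cB β-elimination of the ring silyloxy group gives the enone, the brief exposure to base at 0 °C being chosen to spare the doubly allylic C6–H.

Step 5
Reactants: 10 (4R,5S)-4-[(2E)-4-(tert-butyldimethylsilyloxy)but-2-en-2-yl]-5-methylcyclopent-2-en-1-one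
Product: 11 (4S,5S)-4-[(2E)-4-(tert-butyldimethylsilyloxy)but-2-en-2-yl]-2-iodo-5-methylcyclopent-2-en-1-one
Conditions: I2, pyridine, CH2Cl2, 0 → 23 °C
Reagents that add atoms: iodine, II
Why: α-Iodination of the enone by conjugate addition of pyridine, iodination of the enolate and elimination (Baylis–Hillman-type activation) places the halogen on C3 only, under conditions too weakly basic to touch C6–H.

Step 6
Reactants: 11 (4S,5S)-4-[(2E)-4-(tert-butyldimethylsilyloxy)but-2-en-2-yl]-2-iodo-5-methylcyclopent-2-en-1-one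
Product: 12 (4R,5S)-4-[(2E)-4-(tert-butyldimethylsilyloxy)but-2-en-2-yl]-2-ethyl-5-methylcyclopent-2-en-1-one
Conditions: Et2Zn, Pd(dppf)Cl2 (5 mol %), THF, 0 → 23 °C
Reagents that add atoms: diethylzinc, CC[Zn]CC
Why: Negishi coupling of the α-iodoenone with the alkylzinc installs the C3 ethyl group under non-basic conditions, the wide-bite-angle dppf ligand favouring reductive elimination over β-hydride loss.

Step 7
Reactants: 12 (4R,5S)-4-[(2E)-4-(tert-butyldimethylsilyloxy)but-2-en-2-yl]-2-ethyl-5-methylcyclopent-2-en-1-one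
Product: 13 (1S,4R,5S)-4-[(2E)-4-(tert-butyldimethylsilyloxy)but-2-en-2-yl]-2-ethyl-5-methylcyclopent-2-en-1-ol
Conditions: (R)-2-methyl-CBS-oxazaborolidine (20 mol %), catecholborane, toluene, −78 °C
Reagents that add atoms: none
Why: Corey–Bakshi–Shibata reduction gives 1,2-reduction only, and the (R)-catalyst, which reads the α-ethylalkenyl arm as the large group, should deliver hydride to the face anti to the C5 methyl group to give the C4 (S)-alcohol with the hydroxyl cis to that methyl.

Step 8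
Reactants: 13 (1S,4R,5S)-4-[(2E)-4-(tert-butyldimethylsilyloxy)but-2-en-2-yl]-2-ethyl-5-methylcyclopent-2-en-1-ol; 14 propanoyl chloride
Product: 15 (1S,4R,5S)-4-[(2E)-4-(tert-butyldimethylsilyloxy)but-2-en-2-yl]-2-ethyl-5-methylcyclopent-2-en-1-yl propanoate
Conditions: pyridine, DMAP (cat.), CH2Cl2, 0 °C
Reagents that add atoms: none
Why: Acylation of the secondary allylic alcohol under nucleophilic catalysis gives the propanoate that carries C1, C10 and the C10 methyl group.

Step 9
Reactants: 15 (1S,4R,5S)-4-[(2E)-4-(tert-butyldimethylsilyloxy)but-2-en-2-yl]-2-ethyl-5-methylcyclopent-2-en-1-yl propanoate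
Product: 16 (1S,4R,5S)-2-ethyl-4-[(2E)-4-hydroxybut-2-en-2-yl]-5-methylcyclopent-2-en-1-yl propanoate
Conditions: HF·pyridine, pyridine, THF, 0 → 23 °C
Reagents that add atoms: none
Why: Buffered fluoride cleaves the primary silyl ether (Si–F bond formation) without touching the allylic ester and frees the only allylic alcohol of the molecule.

Step 10
Reactants: 16 (1S,4R,5S)-2-ethyl-4-[(2E)-4-hydroxybut-2-en-2-yl]-5-methylcyclopent-2-en-1-yl propanoate
Product: 17 (1S,4R,5S)-2-ethyl-4-[(2R,3R)-3-(hydroxymethyl)-2-methyloxiran-2-yl]-5-methylcyclopent-2-en-1-yl propanoate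
Conditions: Ti(OiPr)4 (10 mol %), D-(−)-diisopropyl tartrate (12 mol %), t-BuOOH, 4 Å MS, CH2Cl2, −20 °C
Reagents that add atoms: tert-butyl hydroperoxide, CC(C)(C)OO
Why: Sharpless asymmetric epoxidation of this geraniol-type (E)-allylic alcohol with the D-tartrate should give the (2R,3R)-epoxide under reagent control, the ring alkene having no free hydroxyl and staying untouched.

Step 11
Reactants: 17 (1S,4R,5S)-2-ethyl-4-[(2R,3R)-3-(hydroxymethyl)-2-methyloxiran-2-yl]-5-methylcyclopent-2-en-1-yl propanoate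
Product: 22 (1S,4R,4aS,7R,7aS)-1-[(1R)-1,2-dihydroxyethyl]-5-ethyl-1,4,7-trimethyl-4,4a,7,7a-tetrahydrocyclopenta[c]pyran-3(1H)-one, via silyl ether 18 (not isolated), via silyl ketene acetal 19 (not isolated), via bis-silylated acid 20 (not isolated), via epoxy acid 21 (not isolated)
Conditions: Me3SiCl, Et3N, THF, 0 °C; then LiN(iPr)2, −78 → 23 °C, then 50 °C; aq. citric acid; then CSA (cat.), CH2Cl2, 0 → 23 °C
Reagents that add atoms: none
Why: Ireland–Claisen rearrangement of the silyl ketene acetal should move the chirality of C4–O suprafacially to C11 (new C10–C11 bond syn to the departing oxygen and anti to the C6 substituent), after which the freed acid opens the epoxide 6-exo at the tertiary carbon C7 with inversion under acid catalysis, fixing C7 and closing the trans-fused δ-lactone.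

Step 12
Reactants: 22 (1S,4R,4aS,7R,7aS)-1-[(1R)-1,2-dihydroxyethyl]-5-ethyl-1,4,7-trimethyl-4,4a,7,7a-tetrahydrocyclopenta[c]pyran-3(1H)-one
Product: 23 (1S,4R,4aS,7R,7aS)-5-ethyl-1,4,7-trimethyl-3-oxo-1,3,4,4a,7,7a-hexahydrocyclopenta[c]pyran-1-carbaldehyde
Conditions: NaIO4, THF/pH 7 buffer, 0 → 23 °C
Reagents that add atoms: none
Why: Periodate glycol cleavage removes the CH2OH carbon and leaves the C8 aldehyde on the fully substituted C7, which cannot epimerise.

Step 13
Reactants: 24 propyltriphenylphosphonium bromide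
Product: 26 2-(triphenylphosphoranylidene)butanal, via propylidene ylide 25 (not isolated)
Conditions: KOtBu, THF, 0 °C; then HCO2Et, 0 → 23 °C
Reagents that add atoms: ethyl formate, CCOC=O
Why: C-Formylation of the non-stabilised ylide by the formate ester followed by proton loss from the acylphosphonium ion is the standard entry to α-formyl alkylidenephosphoranes.

Step 14
Reactants: 23 (1S,4R,4aS,7R,7aS)-5-ethyl-1,4,7-trimethyl-3-oxo-1,3,4,4a,7,7a-hexahydrocyclopenta[c]pyran-1-carbaldehyde; 26 2-(triphenylphosphoranylidene)butanal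
Product: 27 (2E)-2-ethyl-3-[(1S,4R,4aS,7R,7aS)-5-ethyl-1,4,7-trimethyl-3-oxo-1,3,4,4a,7,7a-hexahydrocyclopenta[c]pyran-1-yl]prop-2-enal
Conditions: toluene, 90 °C
Reagents that add atoms: none
Why: Wittig reaction of the stabilised α-branched ylide is reliably E-selective, so the formyl carbon C12 should end trans and the ethyl group cis to C7, the geometry the key step needs.

Step 15
Reactants: 27 (2E)-2-ethyl-3-[(1S,4R,4aS,7R,7aS)-5-ethyl-1,4,7-trimethyl-3-oxo-1,3,4,4a,7,7a-hexahydrocyclopenta[c]pyran-1-yl]prop-2-enal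
Product: 28 (2E,4E)-4-ethyl-5-[(1S,4R,4aS,7R,7aS)-5-ethyl-1,4,7-trimethyl-3-oxo-1,3,4,4a,7,7a-hexahydrocyclopenta[c]pyran-1-yl]-2-methylpenta-2,4-dienal
Conditions: Ph3P=C(Me)CHO, toluene, 90 °C
Reagents that add atoms: 2-(triphenylphosphoranylidene)propanal, CC(C=O)=P(c1ccccc1)(c1ccccc1)c1ccccc1
Why: A second stabilised-ylide Wittig reaction should add C13 and C14 with E geometry at C12=C13 (C9 trans to C14), the dienal being less electrophilic than the enal so that the chain grows by one unit only.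

Step 16
Reactants: 28 (2E,4E)-4-ethyl-5-[(1S,4R,4aS,7R,7aS)-5-ethyl-1,4,7-trimethyl-3-oxo-1,3,4,4a,7,7a-hexahydrocyclopenta[c]pyran-1-yl]-2-methylpenta-2,4-dienal
Product: 29 (1S,4R,4aS,7R,7aS)-5-ethyl-1-[(1E,3E,5E)-2-ethyl-4-methyl-6-phenylhexa-1,3,5-trien-1-yl]-1,4,7-trimethyl-4,4a,7,7a-tetrahydrocyclopenta[c]pyran-3(1H)-one
Conditions: (EtO)2P(O)CH2Ph, NaN(SiMe3)2, THF, −78 °C; then 28, −78 → 0 °C
Reagents that add atoms: diethyl benzylphosphonate, CCOP(=O)(Cc1ccccc1)OCC
Why: Horner–Wadsworth–Emmons olefination with the preformed benzylphosphonate anion, added cold so that carbonyl addition outruns deprotonation of the lactone, should give the (E)-styryl terminus and complete the triene.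

Step 17
Reactants: 29 (1S,4R,4aS,7R,7aS)-5-ethyl-1-[(1E,3E,5E)-2-ethyl-4-methyl-6-phenylhexa-1,3,5-trien-1-yl]-1,4,7-trimethyl-4,4a,7,7a-tetrahydrocyclopenta[c]pyran-3(1H)-one
Product: 33 (1R,3aR,4R,5S,7aS)-3,5-diethyl-1,4,7-trimethyl-5-[(1E,3E)-2-methyl-4-phenylbuta-1,3-dien-1-yl]-3a,4,5,7a-tetrahydro-1H-indene-4-carboxylic acid, via lithium enolate 30 (not isolated), via silyl ketene acetal 31 (not isolated), via silyl ester 32 (not isolated)
Conditions: LiN(iPr)2, THF/HMPA, −78 °C; t-BuMe2SiCl, −78 → 23 °C; toluene, 90 °C; then 1 M HCl, THF, 23 °C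
Reagents that add atoms: none
Why: LiN(iPr)2 removes the axial C10 hydrogen and the enolate is O-silylated to the cyclic silyl ketene acetal, whose C10=C1–O–C7–C8=C9 array then undergoes a concerted suprafacial [3,3] shift in which C9–C10 forms, C7–O breaks, C7=C8 appears and C1 leaves the ring as the silyl ester (Ireland–Claisen ring contraction of an alkenyl lactone is the closest known reaction type). Ring B closes by this sigmatropic bond formation across the lactone in a boat-shaped six-atom array, the only one the two-atom bridge C11–C6 allows, so the closure is pericyclic and not an ionic exo or endo cyclisation. C10 is set by C7: the alkenyl group stands on the lactone face syn to H-6, the trans ring fusion permits only the boat in which that group is axial, and C9 therefore bonds to this face of the planar C10, which places the carboxyl cis to the diene and the C10 methyl trans to H-11. C9 is set by the E geometry of C8=C9 within that boat, the ethyl group (cis to C7) ending cis to the C10 methyl. The step needs the shift to outrun heterolysis of the triene-stabilised C7–O bond and elimination, and the non-polar medium, the amine-buffered silyl ketene acetal and the charge-stabilising triene (which should also lower the barrier of the polarised transition state) are counted on for that. Dilute acid then frees the acid from its silyl ester in the same flask.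

**Compound list**

1 | but-2-yn-1-ol | CC#CCO | starting material
2 | tert-butyl(but-2-yn-1-yloxy)dimethylsilane | CC#CCO[Si](C)(C)C(C)(C)C | intermediate
3 | chlorobis(cyclopentadienyl)[(2E)-4-(tert-butyldimethylsilyloxy)but-2-en-2-yl]zirconium | Cl[Zr](C1C=CC=C1)(C1C=CC=C1)/C(C)=C/CO[Si](C)(C)C(C)(C)C | intermediate
4 | tert-butyl{[(2E)-3-iodobut-2-en-1-yl]oxy}dimethylsilane | I/C(C)=C/CO[Si](C)(C)C(C)(C)C | intermediate
5 | (S)-4-(tert-butyldimethylsilyloxy)cyclopent-2-en-1-one | O=C1C=C[C@@H](O[Si](C)(C)C(C)(C)C)C1 | starting material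
6 | [4-(tert-butyldimethylsilyloxy)but-2-en-2-yl]lithium, lithium in the place of the iodine of 4 (trans to CH2OSi) | [Li]/C(C)=C/CO[Si](C)(C)C(C)(C)C | intermediate
7 | lithium [(2E)-4-(tert-butyldimethylsilyloxy)but-2-en-2-yl]dimethylzincate | [Li+].C[Zn-](C)/C(C)=C/CO[Si](C)(C)C(C)(C)C | intermediate
8 | lithium dimethyl{[(3R,4S)-4-(tert-butyldimethylsilyloxy)-3-[(2E)-4-(tert-butyldimethylsilyloxy)but-2-en-2-yl]cyclopent-1-en-1-yl]oxy}zincate | [Li+].C[Zn-](C)OC1=C[C@H](/C(C)=C/CO[Si](C)(C)C(C)(C)C)[C@@H](O[Si](C)(C)C(C)(C)C)C1 | intermediate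
9 | (2S,3R,4S)-4-(tert-butyldimethylsilyloxy)-3-[(2E)-4-(tert-butyldimethylsilyloxy)but-2-en-2-yl]-2-methylcyclopentan-1-one | O=C1[C@@H](C)[C@H](/C(C)=C/CO[Si](C)(C)C(C)(C)C)[C@@H](O[Si](C)(C)C(C)(C)C)C1 | intermediate
10 | (4R,5S)-4-[(2E)-4-(tert-butyldimethylsilyloxy)but-2-en-2-yl]-5-methylcyclopent-2-en-1-one | O=C1[C@@H](C)[C@H](/C(C)=C/CO[Si](C)(C)C(C)(C)C)C=C1 | intermediate
11 | (4S,5S)-4-[(2E)-4-(tert-butyldimethylsilyloxy)but-2-en-2-yl]-2-iodo-5-methylcyclopent-2-en-1-one | O=C1[C@@H](C)[C@H](/C(C)=C/CO[Si](C)(C)C(C)(C)C)C=C1I | intermediate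
12 | (4R,5S)-4-[(2E)-4-(tert-butyldimethylsilyloxy)but-2-en-2-yl]-2-ethyl-5-methylcyclopent-2-en-1-one | O=C1[C@@H](C)[C@H](/C(C)=C/CO[Si](C)(C)C(C)(C)C)C=C1CC | intermediate
13 | (1S,4R,5S)-4-[(2E)-4-(tert-butyldimethylsilyloxy)but-2-en-2-yl]-2-ethyl-5-methylcyclopent-2-en-1-ol | O[C@H]1[C@@H](C)[C@H](/C(C)=C/CO[Si](C)(C)C(C)(C)C)C=C1CC | intermediate
14 | propanoyl chloride | CCC(=O)Cl | starting material
15 | (1S,4R,5S)-4-[(2E)-4-(tert-butyldimethylsilyloxy)but-2-en-2-yl]-2-ethyl-5-methylcyclopent-2-en-1-yl propanoate | CCC(=O)O[C@H]1[C@@H](C)[C@H](/C(C)=C/CO[Si](C)(C)C(C)(C)C)C=C1CC | intermediate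
16 | (1S,4R,5S)-2-ethyl-4-[(2E)-4-hydroxybut-2-en-2-yl]-5-methylcyclopent-2-en-1-yl propanoate | CCC(=O)O[C@H]1[C@@H](C)[C@H](/C(C)=C/CO)C=C1CC | intermediate
17 | (1S,4R,5S)-2-ethyl-4-[(2R,3R)-3-(hydroxymethyl)-2-methyloxiran-2-yl]-5-methylcyclopent-2-en-1-yl propanoate | CCC(=O)O[C@H]1[C@@H](C)[C@H]([C@@]2(C)O[C@@H]2CO)C=C1CC | intermediate
18 | trimethylsilyl ether of 17 at the primary hydroxyl | CCC(=O)O[C@H]1[C@@H](C)[C@H]([C@@]2(C)O[C@@H]2CO[Si](C)(C)C)C=C1CC | intermediate
19 | (E)-trimethylsilyl ketene acetal of 18 (1-(trimethylsilyloxy)prop-1-enyl ether of the ring carbinol) | C/C=C(/O[Si](C)(C)C)O[C@H]1[C@@H](C)[C@H]([C@@]2(C)O[C@@H]2CO[Si](C)(C)C)C=C1CC | intermediate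
20 | trimethylsilyl (2R)-2-[(1S,4R,5S)-2-ethyl-4-methyl-5-{(2R,3R)-2-methyl-3-[(trimethylsilyloxy)methyl]oxiran-2-yl}cyclopent-2-en-1-yl]propanoate | CCC1=C[C@@H](C)[C@H]([C@@]2(C)O[C@@H]2CO[Si](C)(C)C)[C@H]1[C@@H](C)C(=O)O[Si](C)(C)C | intermediate
21 | (2R)-2-[(1S,4R,5S)-2-ethyl-5-[(2R,3R)-3-(hydroxymethyl)-2-methyloxiran-2-yl]-4-methylcyclopent-2-en-1-yl]propanoic acid | CCC1=C[C@@H](C)[C@H]([C@@]2(C)O[C@@H]2CO)[C@H]1[C@@H](C)C(=O)O | intermediate
22 | (1S,4R,4aS,7R,7aS)-1-[(1R)-1,2-dihydroxyethyl]-5-ethyl-1,4,7-trimethyl-4,4a,7,7a-tetrahydrocyclopenta[c]pyran-3(1H)-one | CCC1=C[C@@H](C)[C@@H]2[C@@](C)([C@H](O)CO)OC(=O)[C@H](C)[C@@H]12 | intermediate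
23 | (1S,4R,4aS,7R,7aS)-5-ethyl-1,4,7-trimethyl-3-oxo-1,3,4,4a,7,7a-hexahydrocyclopenta[c]pyran-1-carbaldehyde | CCC1=C[C@@H](C)[C@@H]2[C@@](C)(C=O)OC(=O)[C@H](C)[C@@H]12 | intermediate
24 | propyltriphenylphosphonium bromide | CCC[P+](c1ccccc1)(c1ccccc1)c1ccccc1.[Br-] | starting material
25 | propylidenetriphenylphosphorane | CCC=P(c1ccccc1)(c1ccccc1)c1ccccc1 | intermediate
26 | 2-(triphenylphosphoranylidene)butanal | CCC(C=O)=P(c1ccccc1)(c1ccccc1)c1ccccc1 | intermediate
27 | (2E)-2-ethyl-3-[(1S,4R,4aS,7R,7aS)-5-ethyl-1,4,7-trimethyl-3-oxo-1,3,4,4a,7,7a-hexahydrocyclopenta[c]pyran-1-yl]prop-2-enal | CCC1=C[C@@H](C)[C@@H]2[C@@](C)(/C=C(CC)/C=O)OC(=O)[C@H](C)[C@@H]12 | intermediate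
28 | (2E,4E)-4-ethyl-5-[(1S,4R,4aS,7R,7aS)-5-ethyl-1,4,7-trimethyl-3-oxo-1,3,4,4a,7,7a-hexahydrocyclopenta[c]pyran-1-yl]-2-methylpenta-2,4-dienal | CCC1=C[C@@H](C)[C@@H]2[C@@](C)(/C=C(CC)/C=C(C)/C=O)OC(=O)[C@H](C)[C@@H]12 | intermediate
29 | (1S,4R,4aS,7R,7aS)-5-ethyl-1-[(1E,3E,5E)-2-ethyl-4-methyl-6-phenylhexa-1,3,5-trien-1-yl]-1,4,7-trimethyl-4,4a,7,7a-tetrahydrocyclopenta[c]pyran-3(1H)-one | CCC1=C[C@@H](C)[C@@H]2[C@@](C)(/C=C(CC)/C=C(C)/C=C/c3ccccc3)OC(=O)[C@H](C)[C@@H]12 | intermediate
30 | lithium enolate of lactone 29 (C1–O⁻, C1=C10) | CCC1=C[C@@H](C)[C@@H]2[C@@](C)(/C=C(CC)/C=C(C)/C=C/c3ccccc3)OC([O-])=C(C)[C@@H]12.[Li+] | intermediate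
31 | tert-butyldimethylsilyl ketene acetal of lactone 29 | CCC1=C[C@@H](C)[C@@H]2[C@@](C)(/C=C(CC)/C=C(C)/C=C/c3ccccc3)OC(O[Si](C)(C)C(C)(C)C)=C(C)[C@@H]12 | intermediate
32 | tert-butyldimethylsilyl ester of 33 | CCC1=C[C@@H](C)[C@@H]2C(C)=C[C@@](/C=C(C)/C=C/c3ccccc3)(CC)[C@](C)(C(=O)O[Si](C)(C)C(C)(C)C)[C@@H]12 | intermediate
33 | (1R,3aR,4R,5S,7aS)-3,5-diethyl-1,4,7-trimethyl-5-[(1E,3E)-2-methyl-4-phenylbuta-1,3-dien-1-yl]-3a,4,5,7a-tetrahydro-1H-indene-4-carboxylic acid | CCC1=C[C@@H](C)[C@@H]2C(C)=C[C@@](/C=C(C)/C=C/c3ccccc3)(CC)[C@](C)(C(=O)O)[C@@H]12 | target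

**Step count and risks**

Total step count: 17. Longest linear sequence: 16 steps (steps 1 to 12 and 14 to 17, from but-2-yn-1-ol; 14 steps from enone 5).

Steps most likely to fail:

Step 17. The process that may fail is the sigmatropic shift itself. Heterolysis of the tertiary C7–O bond, which the phenyltriene stabilises, can lead to elimination or to recombination without stereocontrol. The crowded boat (two fully substituted termini beside a trans ring fusion) may also not be reached before the ketene acetal decomposes. The fallback keeps the same bond formation but moves it to a stage where the alkene carries no conjugating group. It sets out from enal 27, which is converted with 1,2-bis(trimethylsilyloxy)ethane and catalytic Me3SiOTf (CH2Cl2, −78 °C) into the dioxolane acetal F1. Enolisation and silylation as in step 17 give the silyl ketene acetal F2, which should rearrange on heating to the silyl ester F3. 1 M HCl then cleaves the ester and the acetal to the formyl acid F4. Wittig reaction with Ph3P=C(Me)CHO gives the enal acid F5, and Horner–Wadsworth–Emmons reaction with diethyl benzylphosphonate (2.2 equiv NaN(SiMe3)2) comes back to the route at the target 33.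

Step 11. The process that may fail is survival of the trisubstituted epoxide through silylation, enolisation and warming (opening by chloride under silyl activation, or base-induced isomerisation) before the acid is released. The fallback reverses the order so that no epoxide meets the enolate chemistry. It sets out from propanoate 15, which is rearranged first (LiN(iPr)2, Me3SiCl/Et3N, THF, −78 → 50 °C) through the silyl ketene acetal F6 and the silyl ester F7 to the acid F8. Me3SiCHN2 gives the methyl ester F9, HF·pyridine the allylic alcohol F10, and the Sharpless epoxidation of step 10 the epoxy ester F11. LiOH (THF/H2O) followed by careful acidification comes back to the route at epoxy acid 21, which is closed to 22 with CSA as in step 11.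

Step 14. The process that may fail is carbonyl addition of the stabilised α-branched ylide to an aldehyde that sits on a fully substituted carbon; prolonged heating could then erode the material. The fallback replaces the Wittig reaction by an aldol condensation. It sets out from aldehyde 23, which with 1-(trimethylsilyloxy)but-1-ene and BF3·OEt2 (CH2Cl2, −78 °C; Mukaiyama aldol) should give the β-hydroxy aldehyde F12 as a mixture of isomers at the two new centres. MeSO2Cl/Et3N followed by DBU eliminates it to the thermodynamically preferred (E)-enal, and the sequence comes back to the route at 27.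

Further compounds
F1 | step 17 | dioxolane acetal of enal 27 | CCC1=C[C@@H](C)[C@@H]2[C@@](C)(/C=C(CC)/C3OCCO3)OC(=O)[C@H](C)[C@@H]12
F2 | step 17 | tert-butyldimethylsilyl ketene acetal of F1 | CCC1=C[C@@H](C)[C@@H]2[C@@](C)(/C=C(CC)/C3OCCO3)OC(O[Si](C)(C)C(C)(C)C)=C(C)[C@@H]12
F3 | step 17 | ring-contracted silyl ester with a 1,3-dioxolan-2-yl group on C9 | CCC1=C[C@@H](C)[C@@H]2C(C)=C[C@@](C3OCCO3)(CC)[C@](C)(C(=O)O[Si](C)(C)C(C)(C)C)[C@@H]12
F4 | step 17 | formyl acid (target skeleton with CHO on C9 in place of the dienyl group) | CCC1=C[C@@H](C)[C@@H]2C(C)=C[C@@](C=O)(CC)[C@](C)(C(=O)O)[C@@H]12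
F5 | step 17 | enal acid (target skeleton with (E)-2-methyl-3-oxoprop-1-enyl on C9) | CCC1=C[C@@H](C)[C@@H]2C(C)=C[C@@](/C=C(C)/C=O)(CC)[C@](C)(C(=O)O)[C@@H]12
F6 | step 11 | (E)-trimethylsilyl ketene acetal of propanoate 15 | C/C=C(/O[Si](C)(C)C)O[C@H]1[C@@H](C)[C@H](/C(C)=C/CO[Si](C)(C)C(C)(C)C)C=C1CC
F7 | step 11 | trimethylsilyl ester of acid F8 | CCC1=C[C@@H](C)[C@H](/C(C)=C/CO[Si](C)(C)C(C)(C)C)[C@H]1[C@@H](C)C(=O)O[Si](C)(C)C
F8 | step 11 | 2-[2-ethyl-4-methyl-5-((2E)-4-(tert-butyldimethylsilyloxy)but-2-en-2-yl)cyclopent-2-en-1-yl]propanoic acid | CCC1=C[C@@H](C)[C@H](/C(C)=C/CO[Si](C)(C)C(C)(C)C)[C@H]1[C@@H](C)C(=O)O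
F9 | step 11 | methyl ester of F8 | CCC1=C[C@@H](C)[C@H](/C(C)=C/CO[Si](C)(C)C(C)(C)C)[C@H]1[C@@H](C)C(=O)OC
F10 | step 11 | allylic alcohol from desilylation of F9 | CCC1=C[C@@H](C)[C@H](/C(C)=C/CO)[C@H]1[C@@H](C)C(=O)OC
F11 | step 11 | methyl ester of epoxy acid 21 | CCC1=C[C@@H](C)[C@H]([C@@]2(C)O[C@@H]2CO)[C@H]1[C@@H](C)C(=O)OC
F12 | step 14 | β-hydroxy aldehyde from aldol addition to 23 (mixture at the two new centres) | CCC1=C[C@@H](C)[C@@H]2[C@@](C)(C(O)C(CC)C=O)OC(=O)[C@H](C)[C@@H]12
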